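**Plan**
- Retrosynthesis cuts the four O–H bonds back to methyl ethers and the ring A aryl–C(=O) bond back to an aryl isobutyrate (O→C acyl shift).
- It then cuts both C2–CH3 bonds and the O1–C2 bond of ring C back to the lactone carbonyl of a 4-methoxycoumarin, whose C4–C4a and O1–C2(=O) bonds come from a malonate unit.
- The two aryl–CH2 bonds go back to formaldehyde and two molecules of 3,5-dimethoxy-4-methylphenol.
- Forward: phenol, then the methylene-bridged bisphenol (rings A and B), then a lactone ring fused to ring B, which methyllithium and acid open and reclose as the 2,2-dimethylpyranone ring C; ring A is acylated last and the ethers are cleaved.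
- Enabling feature: C2 of ring C carries two methyl groups and the ring oxygen O1, which is a lactone carbonyl after two methyl additions, and the C4 ketone is latent in a 4-methoxy enol ether.
- The target has no stereocentre, so nothing has to be controlled; the position of O1 next to the bridge carbon C8 is fixed when the coumarin is built on a phenol flanked by the bridge carbon and the future C4a.

Key step: step 6

Remark on the chemistry: ring A is the acylphloroglucinol ring, ring B the benzo ring of the chromanone and ring C its pyranone ring (O1, C2, C3, C4, C4a, C5–C8, C8a). The benzyl group carried through the key step is 6-hydroxy-2,4-dimethoxy-3-methylbenzyl: its methyl lies between the two methoxy groups and its one free ring carbon between OH and OMe. Compounds 1, 4, 6, 10 and 15 are commercial.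

Step 1
Reactants: 1 2,6-dimethoxytoluene
Product: 3 3,5-dimethoxy-4-methylphenol, via aryl pinacol boronate 2 (not isolated)
Conditions: [Ir(OMe)(cod)]2 (1 mol %, cod = 1,5-cyclooctadiene), 4,4'-di-tert-butyl-2,2'-bipyridine (2 mol %), B2pin2 (1.0 equiv), THF, 80 °C; then KHSO5 (Oxone), acetone–H2O, rt
Reagents that add atoms: bis(pinacolato)diboron, CC1(C)OB(OC1(C)C)B1OC(C)(C)C(C)(C)O1 (boron of intermediate 2 only); potassium peroxymonosulfate KHSO5, [K+].[O-]S(=O)(=O)OO (the phenol oxygen)
Why: Iridium-catalysed C–H borylation is sterically controlled and should take the only ring hydrogen of 1 without an ortho substituent (C4, meta to both methoxy groups), and the one-pot peroxymonosulfate oxidation of the boronate (borylation–oxidation phenol synthesis) converts C–B into C–OH at the same carbon.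

Step 2
Reactants: 3 3,5-dimethoxy-4-methylphenol (two molecules); 4 formaldehyde
Product: 5 2,2'-methylenebis(3,5-dimethoxy-4-methylphenol)
Conditions: 37% aq. CH2O (0.25 equiv), cat. H2SO4, AcOH, 0 °C to rt; excess 3 recovered
Reagents that add atoms: none
Why: Acid-catalysed hydroxymethylation followed by Friedel–Crafts benzylation (phenol–formaldehyde condensation) can only use the two equivalent carbons ortho to the hydroxyl of 3, since the para carbon bears the methyl group, and the large excess of 3 should hold the condensation at the dimer.

Step 3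
Reactants: 5 2,2'-methylenebis(3,5-dimethoxy-4-methylphenol); 6 Meldrum's acid
Product: 7 3-{2-[(6-hydroxy-2,4-dimethoxy-3-methylphenyl)methyl]-3,5-dimethoxy-4-methylphenoxy}-3-oxopropanoic acid
Conditions: 6 (0.8 equiv), toluene, 100 °C; cold aq. NaHCO3 extraction returns unreacted 5
Reagents that add atoms: none
Why: Thermal ring opening of Meldrum's acid by a phenol gives the aryl hydrogen malonate with loss of acetone, and with the acylating agent as limiting partner the mono-ester of the symmetric bisphenol should be the main acylated product, separable as a carboxylic acid from neutral 5.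

Step 4
Reactants: 7 3-{2-[(6-hydroxy-2,4-dimethoxy-3-methylphenyl)methyl]-3,5-dimethoxy-4-methylphenoxy}-3-oxopropanoic acid
Product: 8 4-hydroxy-8-[(6-hydroxy-2,4-dimethoxy-3-methylphenyl)methyl]-5,7-dimethoxy-6-methyl-2H-chromen-2-one
Conditions: P2O5 in MeSO3H (Eaton's reagent), 50 °C
Reagents that add atoms: none
Why: Eaton's reagent activates the malonic half ester for intramolecular Friedel–Crafts acylation at the only free carbon of the esterified ring, which is ortho to the ester oxygen and activated by one ortho and one para methoxy group, and the resulting 1,3-dicarbonyl rests as the 4-hydroxycoumarin.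

Step 5
Reactants: 8 4-hydroxy-8-[(6-hydroxy-2,4-dimethoxy-3-methylphenyl)methyl]-5,7-dimethoxy-6-methyl-2H-chromen-2-one
Product: 9 8-[(6-hydroxy-2,4-dimethoxy-3-methylphenyl)methyl]-4,5,7-trimethoxy-6-methyl-2H-chromen-2-one
Conditions: Me2SO4 (1.1 equiv), NaHCO3 (1.5 equiv), acetone, reflux
Reagents that add atoms: dimethyl sulfate, COS(=O)(=O)OC
Why: The enolic 4-hydroxyl is as acidic as a carboxylic acid whereas the ring A phenol is not deprotonated by hydrogen carbonate, so O-alkylation with the hard electrophile dimethyl sulfate (the standard route from 4-hydroxycoumarins to 4-methoxycoumarins) should fall on the 4-oxygen only.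

Step 6
Reactants: 9 8-[(6-hydroxy-2,4-dimethoxy-3-methylphenyl)methyl]-4,5,7-trimethoxy-6-methyl-2H-chromen-2-one; 10 methyllithium
Product: 14 8-[(6-hydroxy-2,4-dimethoxy-3-methylphenyl)methyl]-5,7-dimethoxy-2,2,6-trimethylchroman-4-one, via ring-opened methyl ketone 11 (not isolated), via tertiary allylic carbinol 12 (not isolated), via 4-methoxy-2H-chromene 13 (not isolated)
Conditions: MeLi (4.5 equiv), THF, −78 to 0 °C; then aq. HCl (2 mol/L), THF–H2O, rt
Reagents that add atoms: water, O (the C4 carbonyl oxygen)
Why: One equivalent of MeLi is spent on the ring A phenol, the next adds 1,2 to the lactone carbonyl C2, whose hemiketal alkoxide opens to the ring B phenoxide and the β-methoxy enone 11, and a further equivalent adds to that ketone to give the alkoxide of 12, so both C2–CH3 bonds are formed. Aqueous acid ionises the tertiary allylic carbinol to a methoxy-stabilised allyl cation, the freed phenol oxygen O1 attacks the gem-dimethyl terminus in a 6-endo-trig closure of ring C to give the cyclic enol ether 13, and hydrolysis of the 4-methoxy enol ether then reveals the C4 ketone. The closest known reaction is the addition of methyl Grignard or methyllithium reagents to coumarins with acid cyclisation to 2,2-dimethyl-2H-chromenes, that is double organometal addition to a lactone followed by cyclodehydration. No stereocentre arises because C2 carries two identical methyl groups. The step needs attack at the lactone carbonyl instead of conjugate displacement of the 4-methoxy group, which the hard organolithium at low temperature and the donor-deactivated C4 should secure, and it needs closure through O1 alone, which is secured because the C5 oxygen is still a methyl ether and O1 is the only free phenol on ring B. Excess MeLi at low temperature is used so that addition to ketone 11 outruns its enolisation.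

Step 7
Reactants: 14 8-[(6-hydroxy-2,4-dimethoxy-3-methylphenyl)methyl]-5,7-dimethoxy-2,2,6-trimethylchroman-4-one; 15 isobutyryl chloride
Product: 16 2-[(5,7-dimethoxy-2,2,6-trimethyl-4-oxochroman-8-yl)methyl]-3,5-dimethoxy-4-methylphenyl 2-methylpropanoate
Conditions: Me2CHCOCl (1.2 equiv), Et3N, 4-(dimethylamino)pyridine (5 mol %), CH2Cl2, 0 °C to rt
Reagents that add atoms: none
Why: 4-(Dimethylamino)pyridine-catalysed O-acylation of the single free phenol with an acid chloride is routine esterification, and no other hydroxyl is present.

Step 8
Reactants: 16 2-[(5,7-dimethoxy-2,2,6-trimethyl-4-oxochroman-8-yl)methyl]-3,5-dimethoxy-4-methylphenyl 2-methylpropanoate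
Product: 17 8-{[6-hydroxy-2,4-dimethoxy-3-methyl-5-(2-methylpropanoyl)phenyl]methyl}-5,7-dimethoxy-2,2,6-trimethylchroman-4-one
Conditions: hν (254 nm, quartz), degassed MeCN, rt
Reagents that add atoms: none
Why: Excitation of the aryl ester cleaves the O–acyl bond to a caged phenoxyl and isobutyryl radical pair (photo-Fries rearrangement), and because the para carbon and one ortho carbon of ring A are substituted, recombination and tautomerisation can only place the ketone on the free ortho carbon, under neutral conditions that spare the methyl ethers, the chromanone and the methylene bridge.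

Step 9
Reactants: 17 8-{[6-hydroxy-2,4-dimethoxy-3-methyl-5-(2-methylpropanoyl)phenyl]methyl}-5,7-dimethoxy-2,2,6-trimethylchroman-4-one
Product: 18 5,7-dihydroxy-2,2,6-trimethyl-8-{[2,4,6-trihydroxy-3-methyl-5-(2-methylpropanoyl)phenyl]methyl}chroman-4-one (CNP0186856.0)
Conditions: BBr3 (10 equiv), CH2Cl2, −78 °C to rt; then H2O
Reagents that add atoms: none
Why: BBr3 cleaves the four aryl methyl ethers by bromide attack on the O-methyl carbon of the boron–ether adduct (Lewis-acid ether cleavage), helped by chelation at the two methoxy groups next to a carbonyl, while the ring C oxygen is a vinylogous ester oxygen on a tertiary carbon β to the ketone and should resist coordination and ionisation at low temperature.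

**Compound list**
1 | 2,6-dimethoxytoluene | COc1cccc(OC)c1C | starting material
2 | 2-(3,5-dimethoxy-4-methylphenyl)-4,4,5,5-tetramethyl-1,3,2-dioxaborolane (formed in the flask) | COc1cc(B2OC(C)(C)C(C)(C)O2)cc(OC)c1C | intermediate
3 | 3,5-dimethoxy-4-methylphenol | COc1cc(O)cc(OC)c1C | intermediate
4 | formaldehyde | C=O | starting material
5 | 2,2'-methylenebis(3,5-dimethoxy-4-methylphenol) | COc1cc(O)c(Cc2c(O)cc(OC)c(C)c2OC)c(OC)c1C | intermediate
6 | Meldrum's acid (2,2-dimethyl-1,3-dioxane-4,6-dione) | CC1(C)OC(=O)CC(=O)O1 | starting material
7 | 3-{2-[(6-hydroxy-2,4-dimethoxy-3-methylphenyl)methyl]-3,5-dimethoxy-4-methylphenoxy}-3-oxopropanoic acid | OC(=O)CC(=O)Oc1cc(OC)c(C)c(OC)c1Cc1c(O)cc(OC)c(C)c1OC | intermediate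
8 | 4-hydroxy-8-[(6-hydroxy-2,4-dimethoxy-3-methylphenyl)methyl]-5,7-dimethoxy-6-methyl-2H-chromen-2-one | OC1=CC(=O)Oc2c(Cc3c(O)cc(OC)c(C)c3OC)c(OC)c(C)c(OC)c12 | intermediate
9 | 8-[(6-hydroxy-2,4-dimethoxy-3-methylphenyl)methyl]-4,5,7-trimethoxy-6-methyl-2H-chromen-2-one | COC1=CC(=O)Oc2c(Cc3c(O)cc(OC)c(C)c3OC)c(OC)c(C)c(OC)c12 | intermediate
10 | methyllithium | [Li]C | starting material
11 | (E)-4-{2-hydroxy-3-[(6-hydroxy-2,4-dimethoxy-3-methylphenyl)methyl]-4,6-dimethoxy-5-methylphenyl}-4-methoxybut-3-en-2-one (formed in the flask as its lithium phenoxide) | CC(=O)/C=C(/OC)c1c(OC)c(C)c(OC)c(Cc2c(O)cc(OC)c(C)c2OC)c1O | intermediate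
12 | 2-[(E)-3-hydroxy-1-methoxy-3-methylbut-1-en-1-yl]-6-[(6-hydroxy-2,4-dimethoxy-3-methylphenyl)methyl]-3,5-dimethoxy-4-methylphenol (formed in the flask as its lithium salt) | CC(C)(O)/C=C(/OC)c1c(OC)c(C)c(OC)c(Cc2c(O)cc(OC)c(C)c2OC)c1O | intermediate
13 | 8-[(6-hydroxy-2,4-dimethoxy-3-methylphenyl)methyl]-4,5,7-trimethoxy-2,2,6-trimethyl-2H-chromene (formed in the flask) | COC1=CC(C)(C)Oc2c(Cc3c(O)cc(OC)c(C)c3OC)c(OC)c(C)c(OC)c12 | intermediate
14 | 8-[(6-hydroxy-2,4-dimethoxy-3-methylphenyl)methyl]-5,7-dimethoxy-2,2,6-trimethylchroman-4-one | CC1(C)CC(=O)c2c(OC)c(C)c(OC)c(Cc3c(O)cc(OC)c(C)c3OC)c2O1 | intermediate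
15 | isobutyryl chloride (2-methylpropanoyl chloride) | CC(C)C(Cl)=O | starting material
16 | 2-[(5,7-dimethoxy-2,2,6-trimethyl-4-oxochroman-8-yl)methyl]-3,5-dimethoxy-4-methylphenyl 2-methylpropanoate | CC(C)C(=O)Oc1cc(OC)c(C)c(OC)c1Cc1c(OC)c(C)c(OC)c2c1OC(C)(C)CC2=O | intermediate
17 | 8-{[6-hydroxy-2,4-dimethoxy-3-methyl-5-(2-methylpropanoyl)phenyl]methyl}-5,7-dimethoxy-2,2,6-trimethylchroman-4-one | CC(C)C(=O)c1c(O)c(Cc2c(OC)c(C)c(OC)c3c2OC(C)(C)CC3=O)c(OC)c(C)c1OC | intermediate
18 | 5,7-dihydroxy-2,2,6-trimethyl-8-{[2,4,6-trihydroxy-3-methyl-5-(2-methylpropanoyl)phenyl]methyl}chroman-4-one | Cc1c(O)c(Cc2c(O)c(C)c(O)c3c2OC(C)(C)CC3=O)c(O)c(C(=O)C(C)C)c1O | target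

Total step count: 9. Longest linear sequence: 9 steps (1 to 18).

**Steps most likely to fail**

1. Step 4. The electron-rich diarylmethane may not tolerate warm Eaton's reagent: ipso-protonation can shift or expel the methylene bridge, and the free ring A carbon can be acylated or sulfonylated between molecules, on top of the statistical loss in step 3. The fallback sets out from 5 and avoids strong acid. Acetylation with a deficit of Ac2O in pyridine should give the mono-acetate 2-[(6-hydroxy-2,4-dimethoxy-3-methylphenyl)methyl]-3,5-dimethoxy-4-methylphenyl acetate F1. Photo-Fries rearrangement (254 nm, MeCN; this molecule has no second chromophore) should move the acetyl group to the free ortho carbon and give 1-{2-hydroxy-3-[(6-hydroxy-2,4-dimethoxy-3-methylphenyl)methyl]-4,6-dimethoxy-5-methylphenyl}ethan-1-one F2. NaH and diethyl carbonate in toluene at reflux, then acidification, should close the 4-hydroxycoumarin by Claisen condensation and lactonisation, and the route is rejoined at 8.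

2. Step 8. The chromanone absorbs in the same region as the aryl ester and may drain the excitation by energy transfer, and the product is itself a strong absorber, so the rearrangement may stall while radical escape returns phenol 14. The fallback sets out from 14: direct Friedel–Crafts ortho-acylation with isobutyryl chloride and TiCl4 in CH2Cl2 at 0 °C, the titanium phenoxide directing to the only free ring carbon, comes back to the route at 17. Partial loss of the methyl ether next to the new ketone would not matter because step 9 removes all four. This fallback makes no compound outside the list (F0).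

3. Step 6. Enolisation of the intermediate methyl ketone by MeLi can stop the sequence after one addition, and the acid treatment would then cyclodehydrate to a chromone instead of the chromanone; conjugate displacement of the 4-methoxy group is the second possible leak. The fallback sets out from 9 and uses that mono-addition deliberately. MeLi limited to 2.1 equiv at −78 °C followed by aqueous HCl should give, through the 4-methoxybenzopyrylium ion and its hydrolysis, 8-[(6-hydroxy-2,4-dimethoxy-3-methylphenyl)methyl]-5,7-dimethoxy-2,6-dimethyl-4H-chromen-4-one F3. Conjugate addition of Me2CuLi activated by BF3·OEt2 in THF at −78 °C then builds the quaternary C2, and protonation of the enolate on work-up comes back to the route at 14.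

**Further compounds**
F1 | step 4 | 2-[(6-hydroxy-2,4-dimethoxy-3-methylphenyl)methyl]-3,5-dimethoxy-4-methylphenyl acetate | CC(=O)Oc1cc(OC)c(C)c(OC)c1Cc1c(O)cc(OC)c(C)c1OC
F2 | step 4 | 1-{2-hydroxy-3-[(6-hydroxy-2,4-dimethoxy-3-methylphenyl)methyl]-4,6-dimethoxy-5-methylphenyl}ethan-1-one | CC(=O)c1c(O)c(Cc2c(O)cc(OC)c(C)c2OC)c(OC)c(C)c1OC
F0 | step 8 | none | none
F3 | step 6 | 8-[(6-hydroxy-2,4-dimethoxy-3-methylphenyl)methyl]-5,7-dimethoxy-2,6-dimethyl-4H-chromen-4-one | CC1=CC(=O)c2c(OC)c(C)c(OC)c(Cc3c(O)cc(OC)c(C)c3OC)c2O1
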